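The numbers were set for the occasion; no experiment stands behind them.

Target is what stands after substrate has gone in and over-reaction has taken its share, and over-reaction reaches target through the dissolved part.

    reagent in the reaction phase ⇌ reagent in the second phase, rate k1*([reagent in the reaction phase] - [reagent in the second phase]/K1) per volume of the first phase (K1 = 1.8, k1 = 1.4 s⁻¹)
    substrate + reagent in the reaction phase → target (k2 = 31 M⁻¹ s⁻¹)
    reagent in the reaction phase + target → over-reacted product (k3 = 38 M⁻¹ s⁻¹)
    crystals ⇌ target, rate k4*(cs4 - [target]) while solid is left; crystals form when [target] > cs4 (cs4 = 0.11 mM, k4 = 1.0 s⁻¹)

substrate 5.0 mM; reagent in the second phase 1.50 equiv; time 50 s; volume of the second phase over the first 1.0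

- what is said of target includes crystals
- in the second phase: reagent in the second phase; everything else is in the first
- charges count per volume of the first phase; a concentration in a rate is the amount of a species over the volume of its own phase; every rate counts per litre of the first phase
- crystals is a solid; its amount is given per volume of the solution
- run time (flask): 50 s

- the target and crystals together standing at 50 s, as a percentage of the substrate charged
- the change that raises the amount of target and crystals together at 50 s, in percent of the substrate charged most ("none" if none brings more than 2 percentage points) (red / teal / grey / amber / none)
- amount of target and crystals together at 50 s, in percent of the substrate charged, after amber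

- red: doubling the amount of reagent in the second phase, all else as stated
- teal: doubling the dissolution coefficient of step 4, all else as stated
- grey: doubling the transfer coefficient of step 1, all else as stated
- amber: doubling the solubility in step 4, all else as stated

*Where is the reagent?* At partition, which puts 2.68 mM in the reaction phase and gives substrate a first lifetime of 12.0 s; transfer relaxes in about 0.714 s, faster than that.

*And dissolved target?* Crystals take up the excess over solubility with a lifetime of 1.00 s, shorter than substrate's, so that excess equals making rate times this lifetime.

*Then what does over-reaction cost?* Count substrate lifetimes, the natural logarithm of charge over substrate left. At solubility, each lifetime costs a fixed toll of 2.70% of the charge: the over-reaction constant times solubility, over the target-forming constant times the substrate charge. Reagent cancels from this ratio.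

*How many lifetimes?* Integrating the second-order step with reagent at partition leaves 10.0% of the substrate, which is 2.30 lifetimes and 6.2 percentage points of toll.

*The excess adds what?* With mid-conversion reagent at 1.79 mM, it adds 6.11%. I therefore commit to 77.7% for the flask.

*Amber and teal?* Amber doubles the toll and gives 71.5%. Teal divides the excess term by 2 and gains 3.1 points.

*Weak spot?* Red: I have no figure for it, so my choice of teal stands on that gap.

The forecast gives 77%, teal as the best change and 71% after amber, on the ground that “dissolved target sits above its solubility while crystals form slowly”.

The flask gives 77.3%, with teal the best change at 2.6 points, and 71.8% after amber. Step 2 had 31% of its turnover up to the asked time behind it by 5.00 s, with reagent in the reaction phase at 2.06 mM, and crystallising had 82% of its own behind it by 25.0 s, with dissolved target at 144% of saturation. By 50.0 s this flask held substrate at 12.3% and over-reacted product at 10.4%. That substrate is 2.10 lifetimes, so the toll reckoned at solubility comes to 5.7 points. The amber flask, its toll doubled, ends lower than this flask by 5.5 points.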